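The synthesis rests on disconnecting the lactone C–O bond O1'–C8a' of unit B (the 7-O-linked coumarin). The feature exploited is that C8a' lies para to the C6' methoxy group and ortho to the C4a' side chain, exactly where the radical cation of a 4-aryloxy-3-methoxyphenyl ring accepts its own carboxyl oxygen. One anodic dehydrogenative C–H lactonisation therefore closes the pyranone ring of unit B on a saturated 3-arylpropanoic acid, with no alkene geometry to control. The precursor is that acid, already carrying complete unit A as its C7 acetate through a C3–O–aryl ether; dehydrogenation and deacetylation finish the synthesis.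

Key step: step 6

Remark: unprimed locants refer to unit A (the coumarin with the free 7-OH and the 3-aryloxy group), primed locants to unit B (the coumarin bound through O7'); the target has no stereocentre.

Design note: the C7 phenol of unit A is carried as the acetate that the coumarin-forming step installs anyway. It lowers the electron density of ring A for the electrolysis, shields the phenol from DDQ and is removed last. The acid is electrolysed without added base so that carboxylate (Kolbe-type) oxidation is not invited.

Step 1
Reactants: 1 dihydroferulic acid [3-(4-hydroxy-3-methoxyphenyl)propanoic acid]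
Product: 2 tert-butyl 3-(4-hydroxy-3-methoxyphenyl)propanoate
Conditions: Me2NCH(OtBu)2, toluene, 80 °C
Reagents that add atoms: N,N-dimethylformamide di-tert-butyl acetal, CN(C)C(OC(C)(C)C)OC(C)(C)C
Why: Esterification with a DMF dialkyl acetal: the carboxylic acid protonates the acetal and the carboxylate is tert-butylated within the ion pair, whereas the far less acidic guaiacol OH should not be alkylated at this temperature.

Step 2
Reactants: 2 tert-butyl 3-(4-hydroxy-3-methoxyphenyl)propanoate; 3 benzyl bromoacetate
Product: 4 benzyl 2-[4-(3-tert-butoxy-3-oxopropyl)-2-methoxyphenoxy]acetate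
Conditions: K2CO3, acetone, reflux
Reagents that add atoms: none
Why: Williamson ether synthesis: the phenoxide formed with K2CO3 displaces bromide from the activated α-bromo ester by SN2, and the tert-butyl ester is inert to these conditions.

Step 3
Reactants: 4 benzyl 2-[4-(3-tert-butoxy-3-oxopropyl)-2-methoxyphenoxy]acetate
Product: 5 2-[4-(3-tert-butoxy-3-oxopropyl)-2-methoxyphenoxy]acetic acid
Conditions: H2 (1 atm), Pd/C, EtOAc, rt
Reagents that add atoms: none
Why: Catalytic hydrogenolysis of the benzyl ester over palladium on carbon should free the aryloxyacetic acid, while the tert-butyl ester, the aryl ethers and the arene are untouched.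

Step 4
Reactants: 5 2-[4-(3-tert-butoxy-3-oxopropyl)-2-methoxyphenoxy]acetic acid; 6 2,4-dihydroxy-5-methoxybenzaldehyde
Product: 7 tert-butyl 3-{4-[(7-acetoxy-6-methoxy-2-oxo-2H-chromen-3-yl)oxy]-3-methoxyphenyl}propanoate
Conditions: Ac2O, Et3N, 110 °C
Reagents that add atoms: acetic anhydride, CC(=O)OC(C)=O
Why: Perkin–Oglialoro coumarin synthesis: the mixed anhydride of the aryloxyacetic acid acylates the 2-OH and its activated α-CH2 condenses with the neighbouring aldehyde (aldol–dehydration) to give the 3-aryloxycoumarin, the 4-OH is acetylated by the medium to give the 7-acetate, and the propanoate is kept out of the condensation as its tert-butyl ester.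

Step 5
Reactants: 7 tert-butyl 3-{4-[(7-acetoxy-6-methoxy-2-oxo-2H-chromen-3-yl)oxy]-3-methoxyphenyl}propanoate
Product: 8 3-{4-[(7-acetoxy-6-methoxy-2-oxo-2H-chromen-3-yl)oxy]-3-methoxyphenyl}propanoic acid
Conditions: TFA, CH2Cl2, 0 °C to rt
Reagents that add atoms: none
Why: Acidolysis of the tert-butyl ester (loss of the tert-butyl cation as isobutene) in anhydrous TFA should leave the aryl acetate, the coumarin lactone and the diaryl ether intact.

Step 6
Reactants: 8 3-{4-[(7-acetoxy-6-methoxy-2-oxo-2H-chromen-3-yl)oxy]-3-methoxyphenyl}propanoic acid
Product: 9 6-methoxy-3-[(6-methoxy-2-oxo-3,4-dihydro-2H-chromen-7-yl)oxy]-2-oxo-2H-chromen-7-yl acetate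
Conditions: undivided cell, graphite anode, Pt cathode, Bu4NBF4 (0.1 M), dry HFIP, constant current (2.2 F mol−1), rt, Ar
Reagents that add atoms: none
Why: Proposed new method: one-electron oxidation at graphite should generate the radical cation of the 4-aryloxy-3-methoxyphenyl ring, which HFIP stabilises long enough for the tethered carboxyl oxygen to add at the ring carbon ortho to the chain and para to the methoxy group (directly, or by ipso attack followed by a 1,2-acyloxy shift), after which a second electron transfer and loss of a proton restore aromaticity while the released protons are reduced to H2 at the platinum cathode. The closest known reaction types are the dehydrogenative C(sp2)–H lactonisation of 3-arylpropanoic acids to 3,4-dihydrocoumarins with PhI(OCOCF3)2 and BF3·OEt2, and the anodic lactonisation of 2-arylbenzoic acids to benzocoumarins; anodic closure of a 3-arylpropanoic acid is the extension proposed here. The single ring formed, the dihydropyranone of unit B, closes by six-membered O-attack on the arene radical cation (formally 6-endo with respect to the C4a'–C8a' bond), or by 5-exo spiro closure at the ipso carbon and ring expansion, both forming O1'–C8a'. No stereocentre is created. Two selectivities are needed: ring B must be oxidised before ring A, which the electron-withdrawing lactone carbonyl and O-acetyl group of unit A secure, and the oxygen must bond to the carbon para to the methoxy group and not to the one between the chain and the methoxy group, which the higher positive charge density para to the donor and the crowding of the doubly flanked ortho site secure. Dry HFIP keeps water from intercepting the ipso cation, which would otherwise cleave the diaryl ether, and the lactone product, bearing an acyloxy group in place of a hydrogen, is harder to oxidise than the acid and should survive.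

Step 7
Reactants: 9 6-methoxy-3-[(6-methoxy-2-oxo-3,4-dihydro-2H-chromen-7-yl)oxy]-2-oxo-2H-chromen-7-yl acetate
Product: 10 6-methoxy-3-[(6-methoxy-2-oxo-2H-chromen-7-yl)oxy]-2-oxo-2H-chromen-7-yl acetate
Conditions: DDQ, 1,4-dioxane, reflux
Reagents that add atoms: none
Why: DDQ dehydrogenation of a 3,4-dihydrocoumarin: hydride abstraction from the benzylic C4'–H, assisted by the para 7'-aryloxy oxygen, followed by loss of a C3' proton should give the conjugated coumarin, and the acetate keeps the C7 phenol from being oxidised by the quinone.

Step 8
Reactants: 10 6-methoxy-3-[(6-methoxy-2-oxo-2H-chromen-7-yl)oxy]-2-oxo-2H-chromen-7-yl acetate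
Product: 11 7-hydroxy-6-methoxy-3-[(6-methoxy-2-oxo-2H-chromen-7-yl)oxy]-2H-chromen-2-one (target)
Conditions: K2CO3 (cat.), MeOH/CH2Cl2, 0 °C to rt; then 1 M HCl
Reagents that add atoms: none
Why: Base-catalysed transesterification (Zemplén-type methanolysis) should cleave the phenolic acetate much faster than methoxide opens the conjugated coumarin lactones, and acidification on work-up re-closes any lactone that has opened reversibly.

Compound list
1 | dihydroferulic acid, 3-(4-hydroxy-3-methoxyphenyl)propanoic acid | COc1cc(CCC(O)=O)ccc1O | starting material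
2 | tert-butyl 3-(4-hydroxy-3-methoxyphenyl)propanoate | COc1cc(CCC(=O)OC(C)(C)C)ccc1O | intermediate
3 | benzyl bromoacetate | BrCC(=O)OCc1ccccc1 | starting material
4 | benzyl 2-[4-(3-tert-butoxy-3-oxopropyl)-2-methoxyphenoxy]acetate | COc1cc(CCC(=O)OC(C)(C)C)ccc1OCC(=O)OCc1ccccc1 | intermediate
5 | 2-[4-(3-tert-butoxy-3-oxopropyl)-2-methoxyphenoxy]acetic acid | COc1cc(CCC(=O)OC(C)(C)C)ccc1OCC(O)=O | intermediate
6 | 2,4-dihydroxy-5-methoxybenzaldehyde | COc1cc(C=O)c(O)cc1O | starting material
7 | tert-butyl 3-{4-[(7-acetoxy-6-methoxy-2-oxo-2H-chromen-3-yl)oxy]-3-methoxyphenyl}propanoate | CC(=O)Oc1cc2oc(=O)c(Oc3ccc(CCC(=O)OC(C)(C)C)cc3OC)cc2cc1OC | intermediate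
8 | 3-{4-[(7-acetoxy-6-methoxy-2-oxo-2H-chromen-3-yl)oxy]-3-methoxyphenyl}propanoic acid | CC(=O)Oc1cc2oc(=O)c(Oc3ccc(CCC(O)=O)cc3OC)cc2cc1OC | intermediate
9 | 6-methoxy-3-[(6-methoxy-2-oxo-3,4-dihydro-2H-chromen-7-yl)oxy]-2-oxo-2H-chromen-7-yl acetate | CC(=O)Oc1cc2oc(=O)c(Oc3cc4OC(=O)CCc4cc3OC)cc2cc1OC | intermediate
10 | 6-methoxy-3-[(6-methoxy-2-oxo-2H-chromen-7-yl)oxy]-2-oxo-2H-chromen-7-yl acetate | CC(=O)Oc1cc2oc(=O)c(Oc3cc4oc(=O)ccc4cc3OC)cc2cc1OC | intermediate
11 | 7-hydroxy-6-methoxy-3-[(6-methoxy-2-oxo-2H-chromen-7-yl)oxy]-2H-chromen-2-one | COc1cc2cc(Oc3cc4oc(=O)ccc4cc3OC)c(=O)oc2cc1O | target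

Total step count: 8. Longest linear sequence: 8 steps (1 → 2 → 4 → 5 → 7 → 8 → 9 → 10 → 11); compounds 3 and 6 enter as purchased materials.

Steps most likely to fail

1. Step 6 (Proposed new method). The radical cation may lose a benzylic proton and be oxidised further in the side chain, the ipso cation may be intercepted by adventitious nucleophiles with cleavage of the diaryl ether, or the anode may foul, so that C–O closure does not compete. The fallback uses known chemistry only, sets out from 6 and returns at 10, and builds the lactone of unit B by olefination instead of C–H oxidation. Aldehyde 6 with ethyl (triphenylphosphoranylidene)acetate in refluxing N,N-diethylaniline (Wittig olefination with lactonisation in the same pot) should give scopoletin F1 (7-hydroxy-6-methoxy-2H-chromen-2-one). O-Alkylation with tert-butyl bromoacetate (K2CO3, acetone, reflux) should give tert-butyl 2-[(6-methoxy-2-oxo-2H-chromen-7-yl)oxy]acetate F2, chosen over the benzyl ester so that no hydrogenation is run on a coumarin. TFA in CH2Cl2 should then give 2-[(6-methoxy-2-oxo-2H-chromen-7-yl)oxy]acetic acid F3. Perkin–Oglialoro condensation of F3 with a second portion of 6 (Ac2O, Et3N, 110 °C) should deliver 10 directly, and step 8 follows unchanged.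

2. Step 7. Hydride abstraction from C4' may be too slow, since the benzylic cation is supported only by the 7'-aryloxy oxygen and the lactone oxygen, and prolonged heating with the quinone may then degrade the material. The fallback sets out from 9 and returns at 10 by radical benzylic bromination and dehydrobromination. NBS with catalytic AIBN in PhCF3 at 80 °C should give 3-[(4-bromo-6-methoxy-2-oxo-3,4-dihydro-2H-chromen-7-yl)oxy]-6-methoxy-2-oxo-2H-chromen-7-yl acetate F4 (racemic, used crude). Et3N in CH2Cl2 at room temperature should then remove HBr, driven by conjugation, to give 10.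

3. Step 4. At 110 °C the condensation may stall at O-acylated aldehydes, or be accompanied by partial loss of the tert-butyl ester and acyl scrambling between the two phenols. The fallback sets out from 6 and 5 and returns at 7 by a stepwise assembly at low temperature. Selective acetylation of the non-chelated 4-OH of 6 (Ac2O, 1 equiv, pyridine, CH2Cl2, 0 °C) should give 4-formyl-5-hydroxy-2-methoxyphenyl acetate F5. Steglich esterification of F5 with acid 5 (EDC·HCl, DMAP, CH2Cl2, 0 °C to rt) should give 5-acetoxy-2-formyl-4-methoxyphenyl 2-[4-(3-tert-butoxy-3-oxopropyl)-2-methoxyphenoxy]acetate F6. DBU in MeCN at 50 °C should then trigger intramolecular Knoevenagel-type aldol condensation and dehydration to 7.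

Further compounds
F1 | step 6 | scopoletin, 7-hydroxy-6-methoxy-2H-chromen-2-one | COc1cc2ccc(=O)oc2cc1O
F2 | step 6 | tert-butyl 2-[(6-methoxy-2-oxo-2H-chromen-7-yl)oxy]acetate | COc1cc2ccc(=O)oc2cc1OCC(=O)OC(C)(C)C
F3 | step 6 | 2-[(6-methoxy-2-oxo-2H-chromen-7-yl)oxy]acetic acid | COc1cc2ccc(=O)oc2cc1OCC(O)=O
F4 | step 7 | 3-[(4-bromo-6-methoxy-2-oxo-3,4-dihydro-2H-chromen-7-yl)oxy]-6-methoxy-2-oxo-2H-chromen-7-yl acetate (racemic) | CC(=O)Oc1cc2oc(=O)c(Oc3cc4OC(=O)CC(Br)c4cc3OC)cc2cc1OC
F5 | step 4 | 4-formyl-5-hydroxy-2-methoxyphenyl acetate | COc1cc(C=O)c(O)cc1OC(C)=O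
F6 | step 4 | 5-acetoxy-2-formyl-4-methoxyphenyl 2-[4-(3-tert-butoxy-3-oxopropyl)-2-methoxyphenoxy]acetate | COc1cc(C=O)c(OC(=O)COc2ccc(CCC(=O)OC(C)(C)C)cc2OC)cc1OC(C)=O
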